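Ring B of the 1,2-dihydronaphthalene (C1 bears the pyranone, C2 the acid, C3 the methyl ester) is built by a [3+3] annulation in one flask. The C2–C3–C4 unit, whose carboxyl carbon stands gamma to C4, is the open form of a 5-alkoxybutenolide, so methyl (2R)-2-menthyloxy-5-oxo-2,5-dihydrofuran-3-carboxylate acts as a chiral 1,3-dielectrophile. C1, acidic through the pyranone C4'=C3'–C2'=O vinylogy, adds as a lithium carbanion (C1–C2, C2 set anti to the acetal); the lactone opens to the free C2 acid; acid then closes C4 onto C4a, the arene carbon para to the C7 oxygen, with loss of menthol (C4–C4a, C3=C4). The precursor is a 4-(3,4-dimethoxybenzyl)pyranone ester.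

Key step: step 7

Assumption: the two acetal epimers of 13 are separable and conjugate addition to 13 occurs anti to the menthyloxy group, as is usual for 5-menthyloxybutenolides. Locants C1 to C8a are those of the dihydronaphthalene core; primed locants are those of the pyranone.

Step 1
Reactants: 1 ethyl 3-methylbut-2-enoate; 2 diethyl oxalate
Product: 4 4-methyl-2-oxo-2H-pyran-6-carboxylic acid, via potassium dienolate 3 (not isolated)
Conditions: KOEt, Et2O–EtOH, 0 °C to rt; then concd aq HCl, reflux
Reagents that add atoms: water, O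
Why: Claisen condensation of the gamma-methyl group with the oxalate gives the (2Z,4Z)-dienolate, whose enol oxygen lactonises onto the cis ester under acid while hot acid hydrolyses the remaining ethyl ester, the classical oxalate route to 2-pyranone-6-carboxylic acids.

Step 2
Reactants: 4 4-methyl-2-oxo-2H-pyran-6-carboxylic acid
Product: 5 tert-butyl 4-methyl-2-oxo-2H-pyran-6-carboxylate
Conditions: tert-butyl 2,2,2-trichloroacetimidate, CH2Cl2–cyclohexane, rt
Reagents that add atoms: tert-butyl 2,2,2-trichloroacetimidate, CC(C)(C)OC(=N)C(Cl)(Cl)Cl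
Why: The acid protonates the imidate and is O-alkylated by tert-butyl cation transfer under near-neutral conditions that should leave the 2-pyranone lactone untouched (imidate esterification).

Step 3
Reactants: 5 tert-butyl 4-methyl-2-oxo-2H-pyran-6-carboxylate
Product: 6 tert-butyl 4-(bromomethyl)-2-oxo-2H-pyran-6-carboxylate
Conditions: N-bromosuccinimide, AIBN (cat.), PhCF3, 85 °C
Reagents that add atoms: N-bromosuccinimide, O=C1CCC(=O)N1Br
Why: Wohl–Ziegler radical bromination should take place at the 4-methyl group, the only allylic-type C–H position, as with 4-methylcoumarins and 4-methyl-2-pyranones.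

Step 4
Reactants: 6 tert-butyl 4-(bromomethyl)-2-oxo-2H-pyran-6-carboxylate; 7 (3,4-dimethoxyphenyl)boronic acid
Product: 8 tert-butyl 4-[(3,4-dimethoxyphenyl)methyl]-2-oxo-2H-pyran-6-carboxylate
Conditions: Pd(PPh3)4 (5 mol %), K3PO4, toluene–H2O, 70 °C
Reagents that add atoms: none
Why: Suzuki–Miyaura sp3–sp2 coupling, in which oxidative addition into the allylic-type C–Br bond is fast and the diarylmethane should form as with 4-(halomethyl)coumarins.

Step 5
Reactants: 9 methyl furan-3-carboxylate
Product: 11 methyl 2-hydroxy-5-oxo-2,5-dihydrofuran-3-carboxylate (racemic), via furan endoperoxide 10 (not isolated)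
Conditions: O2, visible light, tetraphenylporphyrin (cat.), iPr2NEt, CH2Cl2, −78 °C
Reagents that add atoms: dioxygen, O=O
Why: Singlet-oxygen [4+2] cycloaddition gives endoperoxide 10, and the hindered amine should remove the C5 proton (gamma to the ester and less hindered) in a Kornblum–DeLaMare rearrangement, so that C5 becomes the lactone carbonyl and C2 the lactol carbon.

Step 6
Reactants: 11 methyl 2-hydroxy-5-oxo-2,5-dihydrofuran-3-carboxylate; 12 (1R,2S,5R)-menthol
Product: 13 methyl (2R)-2-{[(1R,2S,5R)-5-methyl-2-(propan-2-yl)cyclohexyl]oxy}-5-oxo-2,5-dihydrofuran-3-carboxylate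
Conditions: TsOH·H2O (cat.), toluene, reflux with removal of water; crystallisation of the (2R)-epimer, mother liquor re-equilibrated with acid
Reagents that add atoms: none
Why: Acid-catalysed lactol acetalisation (pseudo-ester formation) through the furanone oxocarbenium ion gives both acetal epimers, which equilibrate under the acid, so the (2R)-epimer should be obtainable by crystallisation with recycling, as for the parent 5-menthyloxybutenolide.

Step 7
Reactants: 8 tert-butyl 4-[(3,4-dimethoxyphenyl)methyl]-2-oxo-2H-pyran-6-carboxylate; 13 methyl (2R)-2-{[(1R,2S,5R)-5-methyl-2-(propan-2-yl)cyclohexyl]oxy}-5-oxo-2,5-dihydrofuran-3-carboxylate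
Product: 17 (2S)-1-(6-carboxy-2-oxo-2H-pyran-4-yl)-6,7-dimethoxy-3-(methoxycarbonyl)-1,2-dihydronaphthalene-2-carboxylic acid as both C1 epimers, via lithium carbanion 14 (not isolated), via lactone ester enolate 15 (not isolated), via ring-opened lithium carboxylate 16 (not isolated)
Conditions: LiN(SiMe3)2 (1.05 equiv), toluene–THF, −78 °C; 13, −78 to −20 °C; then excess CF3CO2H–CH2Cl2, 0 °C to rt, argon
Reagents that add atoms: none
Why: LiN(SiMe3)2 removes the C1 proton of 8 (benzylic and gamma to the pyranone carbonyl), and carbanion 14 adds in a vinylogous Michael addition to the unsubstituted alkene carbon of 13 (beta to the methyl ester) from the face anti to the menthyloxy group, which forms C1–C2 and sets C2 as S in enolate 15. Enolate 15 then expels the ring carboxylate in the beta-elimination that ends a Stobbe condensation, giving carboxylate 16 with a beta-menthyloxyacrylate; in CF3CO2H this is C-protonated to an oxocarbenium ion at C4, which C4a attacks in a 6-exo-trig Friedel–Crafts closure of ring B, and loss of menthol from the benzylic ether gives the conjugated C3=C4 bond while the tert-butyl ester is cleaved. The closest known reaction types are conjugate additions of lithium enolates to 5-menthyloxybutenolides, the Stobbe lactone opening, and acid-mediated arene cyclisations onto beta-alkoxyacrylates and aryl acetals (Pechmann and Bradsher types). C2 is controlled by the acetal stereocentre, which is C4 of the product and is erased when C4 becomes trigonal; C1 forms without reliable control and is corrected in step 8. The step needs addition at the CH carbon (expected on steric grounds, as with citraconate-type acceptors), addition faster than proton transfer from the acetal C–H (preformed carbanion at −78 °C), and arene attack at C4a (para to the C7 methoxy group and less hindered than C8). C2 should stay configurationally intact because it remains alpha to a carboxylate or carboxylic acid throughout.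

Step 8
Reactants: 17 (2S)-1-(6-carboxy-2-oxo-2H-pyran-4-yl)-6,7-dimethoxy-3-(methoxycarbonyl)-1,2-dihydronaphthalene-2-carboxylic acid as both C1 epimers
Product: 18 (1R,2S)-1-(6-carboxy-2-oxo-2H-pyran-4-yl)-6,7-dimethoxy-3-(methoxycarbonyl)-1,2-dihydronaphthalene-2-carboxylic acid (trans)
Conditions: DBU (4 equiv), MeCN, 50 °C, argon; aq HCl work-up
Reagents that add atoms: none
Why: Base-mediated thermodynamic epimerisation at C1, the only readily deprotonated C–H (benzylic and gamma to the pyranone carbonyl; C2 is alpha to a carboxylate), should converge on the trans isomer, in which the 1-pyranonyl and 2-carboxyl groups sit pseudo-axial and avoid peri and allylic strain.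

Step 9
Reactants: 18 (1R,2S)-1-(6-carboxy-2-oxo-2H-pyran-4-yl)-6,7-dimethoxy-3-(methoxycarbonyl)-1,2-dihydronaphthalene-2-carboxylic acid
Product: 19 (1R,2S)-1-(6-carboxy-2-oxo-2H-pyran-4-yl)-6,7-dihydroxy-3-(methoxycarbonyl)-1,2-dihydronaphthalene-2-carboxylic acid (CNP0333269.1)
Conditions: BBr3 (8 equiv), CH2Cl2, −78 to 0 °C, argon; then H2O
Reagents that add atoms: none
Why: Lewis-acid ether cleavage, in which BBr3 should cleave the two aryl methyl ethers faster than the conjugated methyl ester at low temperature, the aryl borate being hydrolysed on work-up without touching either stereocentre.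

Compound list
1 | ethyl 3-methylbut-2-enoate | CC(C)=CC(=O)OCC | starting material
2 | diethyl oxalate | CCOC(=O)C(=O)OCC | starting material
3 | potassium (2Z,4Z)-1,6-diethoxy-4-methyl-1,6-dioxohexa-2,4-dien-2-olate | [O-]/C(C(=O)OCC)=C\C(C)=C/C(=O)OCC.[K+] | intermediate
4 | 4-methyl-2-oxo-2H-pyran-6-carboxylic acid | CC1=CC(=O)OC(C(=O)O)=C1 | intermediate
5 | tert-butyl 4-methyl-2-oxo-2H-pyran-6-carboxylate | CC1=CC(=O)OC(C(=O)OC(C)(C)C)=C1 | intermediate
6 | tert-butyl 4-(bromomethyl)-2-oxo-2H-pyran-6-carboxylate | BrCC1=CC(=O)OC(C(=O)OC(C)(C)C)=C1 | intermediate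
7 | (3,4-dimethoxyphenyl)boronic acid | COc1ccc(B(O)O)cc1OC | starting material
8 | tert-butyl 4-[(3,4-dimethoxyphenyl)methyl]-2-oxo-2H-pyran-6-carboxylate | COc1ccc(CC2=CC(=O)OC(C(=O)OC(C)(C)C)=C2)cc1OC | intermediate
9 | methyl furan-3-carboxylate | COC(=O)c1ccoc1 | starting material
10 | methyl 2,3,7-trioxabicyclo[2.2.1]hept-5-ene-5-carboxylate (racemic endoperoxide) | COC(=O)C1=CC2OOC1O2 | intermediate
11 | methyl 2-hydroxy-5-oxo-2,5-dihydrofuran-3-carboxylate (racemic) | COC(=O)C1=CC(=O)OC1O | intermediate
12 | (1R,2S,5R)-menthol | CC(C)[C@@H]1CC[C@@H](C)C[C@H]1O | starting material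
13 | methyl (2R)-2-{[(1R,2S,5R)-5-methyl-2-(propan-2-yl)cyclohexyl]oxy}-5-oxo-2,5-dihydrofuran-3-carboxylate | COC(=O)C1=CC(=O)O[C@H]1O[C@@H]1C[C@H](C)CC[C@H]1C(C)C | intermediate
14 | lithium salt of 8 deprotonated at the benzylic carbon C1 (delocalised dienolate, drawn as the carbanion) | COc1ccc([CH-]C2=CC(=O)OC(C(=O)OC(C)(C)C)=C2)cc1OC.[Li+] | intermediate
15 | lithium ester enolate of the conjugate adduct, lactone intact, acetal carbon R, C2 S with the new substituent trans to menthyloxy, both C1 epimers | COC([O-])=C1[C@H](O[C@@H]2C[C@H](C)CC[C@H]2C(C)C)OC(=O)[C@H]1C(c1ccc(OC)c(OC)c1)C1=CC(=O)OC(C(=O)OC(C)(C)C)=C1.[Li+] | intermediate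
16 | lithium (2S)-2-{[6-(tert-butoxycarbonyl)-2-oxo-2H-pyran-4-yl](3,4-dimethoxyphenyl)methyl}-3-(methoxycarbonyl)-4-(menthyloxy)but-3-enoate, both C1 epimers, enol ether geometry not fixed | COC(=O)C(=CO[C@@H]1C[C@H](C)CC[C@H]1C(C)C)[C@@H](C(=O)[O-])C(c1ccc(OC)c(OC)c1)C1=CC(=O)OC(C(=O)OC(C)(C)C)=C1.[Li+] | intermediate
17 | (2S)-1-(6-carboxy-2-oxo-2H-pyran-4-yl)-6,7-dimethoxy-3-(methoxycarbonyl)-1,2-dihydronaphthalene-2-carboxylic acid, both C1 epimers | COC(=O)C1=Cc2cc(OC)c(OC)cc2C(c2cc(C(=O)O)oc(=O)c2)[C@@H]1C(=O)O | intermediate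
18 | (1R,2S)-1-(6-carboxy-2-oxo-2H-pyran-4-yl)-6,7-dimethoxy-3-(methoxycarbonyl)-1,2-dihydronaphthalene-2-carboxylic acid | COC(=O)C1=Cc2cc(OC)c(OC)cc2[C@@H](c2cc(C(=O)O)oc(=O)c2)[C@@H]1C(=O)O | intermediate
19 | (1R,2S)-1-(6-carboxy-2-oxo-2H-pyran-4-yl)-6,7-dihydroxy-3-(methoxycarbonyl)-1,2-dihydronaphthalene-2-carboxylic acid | COC(=O)C1=Cc2cc(O)c(O)cc2[C@@H](c2cc(C(=O)O)oc(=O)c2)[C@@H]1C(=O)O | target

Total step count: 9. Longest linear sequence: 7 steps (steps 1, 2, 3, 4, 7, 8, 9).

Steps most likely to fail

Step 7. Proton transfer from the acidic acetal C–H of 13 to carbanion 14 may outrun conjugate addition, which would give a furanolate, scramble the acetal configuration and lower both conversion and the enantiomeric purity at C2. Addition at the ester-bearing alkene carbon is a second possible failure. The fallback sets out from 8 and comes back at 17 without any butenolide. Compound 8 is brominated para to the C7 methoxy group (N-bromosuccinimide, MeCN, 0 °C) to give aryl bromide F1. Methyl acrylate and tert-butyl glyoxylate are joined in a DABCO-mediated Morita–Baylis–Hillman reaction to give allylic alcohol F2, which is converted with Boc2O and DMAP into tert-butyl carbonate F3. A cinchona-alkaloid-catalysed asymmetric allylic alkylation of F1 with F3 (SN2'–SN2', for example (DHQD)2AQN or its pseudo-enantiomer, chosen for the 2S sense) forms C1–C2 and gives acrylate F4. An intramolecular 6-endo Heck reaction (Pd(OAc)2, P(o-tol)3, Et3N, MeCN, 80 °C) forms C4–C4a and gives di-tert-butyl ester F5, and CF3CO2H cleaves both tert-butyl esters to give 17.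

Step 6. The two acetal epimers of 13 may co-crystallise or interconvert during purification, so that diastereomerically pure (2R)-13 is not available and C2 is formed with low enantiomeric purity. The fallback sets out from 11 and comes back at 18 by resolution instead of auxiliary control. Compound 11 is converted with methanol and TsOH into racemic methyl pseudo-ester F6. Steps 7 and 8 are run with F6 in place of 13 to give racemic epimer mixture F7 and then racemic trans diacid F8. F8 is resolved by chromatography on a chiral stationary phase, or by crystallisation of its salt with one enantiomer of 1-phenylethylamine, to give 18.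

Step 9. Cleavage of the C3 methyl ester, or attack of bromide on the pyranone, may compete with cleavage of the two aryl methyl ethers. The fallback sets out from 6 and comes back at 19 with a different catechol protecting group. Compound 6 is coupled as in step 4 with commercial (1,3-benzodioxol-5-yl)boronic acid to give benzodioxole pyranone F9, which is carried through steps 7 and 8 to methylenedioxy diacid F10 and trans methylenedioxy diacid F11. BCl3 (CH2Cl2, −78 °C to rt, then aqueous methanol) opens the methylenedioxy ring, a reagent that should leave methyl esters intact, and gives 19.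

Further compounds
F1 | step 7 | tert-butyl 4-[(2-bromo-4,5-dimethoxyphenyl)methyl]-2-oxo-2H-pyran-6-carboxylate | COc1cc(Br)c(CC2=CC(=O)OC(C(=O)OC(C)(C)C)=C2)cc1OC
F2 | step 7 | 4-tert-butyl 1-methyl 3-hydroxy-2-methylidenebutanedioate (racemic) | C=C(C(=O)OC)C(O)C(=O)OC(C)(C)C
F3 | step 7 | 4-tert-butyl 1-methyl 3-[(tert-butoxycarbonyl)oxy]-2-methylidenebutanedioate (racemic) | C=C(C(=O)OC)C(OC(=O)OC(C)(C)C)C(=O)OC(C)(C)C
F4 | step 7 | 4-tert-butyl 1-methyl (3S)-3-{(2-bromo-4,5-dimethoxyphenyl)[6-(tert-butoxycarbonyl)-2-oxo-2H-pyran-4-yl]methyl}-2-methylidenebutanedioate, both epimers at the diarylmethine carbon | C=C(C(=O)OC)[C@@H](C(=O)OC(C)(C)C)C(c1cc(OC)c(OC)cc1Br)C1=CC(=O)OC(C(=O)OC(C)(C)C)=C1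
F5 | step 7 | 2-tert-butyl 3-methyl (2S)-1-[6-(tert-butoxycarbonyl)-2-oxo-2H-pyran-4-yl]-6,7-dimethoxy-1,2-dihydronaphthalene-2,3-dicarboxylate, both C1 epimers | COC(=O)C1=Cc2cc(OC)c(OC)cc2C(c2cc(C(=O)OC(C)(C)C)oc(=O)c2)[C@@H]1C(=O)OC(C)(C)C
F6 | step 6 | methyl 2-methoxy-5-oxo-2,5-dihydrofuran-3-carboxylate (racemic) | COC(=O)C1=CC(=O)OC1OC
F7 | step 6 | 1-(6-carboxy-2-oxo-2H-pyran-4-yl)-6,7-dimethoxy-3-(methoxycarbonyl)-1,2-dihydronaphthalene-2-carboxylic acid, racemic mixture of C1 epimers | COC(=O)C1=Cc2cc(OC)c(OC)cc2C(c2cc(C(=O)O)oc(=O)c2)C1C(=O)O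
F8 | step 6 | racemic trans-1-(6-carboxy-2-oxo-2H-pyran-4-yl)-6,7-dimethoxy-3-(methoxycarbonyl)-1,2-dihydronaphthalene-2-carboxylic acid (1R,2S and 1S,2R) | COC(=O)C1=Cc2cc(OC)c(OC)cc2[C@@H](c2cc(C(=O)O)oc(=O)c2)[C@@H]1C(=O)O.COC(=O)C1=Cc2cc(OC)c(OC)cc2[C@H](c2cc(C(=O)O)oc(=O)c2)[C@H]1C(=O)O
F9 | step 9 | tert-butyl 4-(1,3-benzodioxol-5-ylmethyl)-2-oxo-2H-pyran-6-carboxylate | CC(C)(C)OC(=O)C1=CC(Cc2ccc3OCOc3c2)=CC(=O)O1
F10 | step 9 | methylenedioxy analogue of 17, (2S) with both epimers at the pyranone-bearing carbon | COC(=O)C1=Cc2cc3OCOc3cc2C(c2cc(C(=O)O)oc(=O)c2)[C@@H]1C(=O)O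
F11 | step 9 | methylenedioxy analogue of 18, trans, configured as in 18 | COC(=O)C1=Cc2cc3OCOc3cc2[C@@H](c2cc(C(=O)O)oc(=O)c2)[C@@H]1C(=O)O
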